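**Retrosynthetic overview**
1. The last C–C bond cut is C6 acyl carbon–CH2: a chromene N-methoxy-N-methylamide plus a 2-(4-silyloxyphenyl)ethyl Grignard reagent made from 2-(4-hydroxyphenyl)ethanol.
2. Ring B (pyran; O1–C2 and C4–C4a) is cut to methyl 2,4-dihydroxy-3-prenylbenzoate and 3-methylbut-2-enal; the prenyl group blocks the carbon between the two oxygens, so only the linear chromene can form.
3. Feature carrying the strategy: in ring A (C4a, C5, C6, C7, C8, C8a) the oxygens on C7 and C8a flank the prenyl-bearing C8 exactly as the carbonyls of a cyclohexane-1,3-dione flank C2, and C6 carries a carboxyl-level carbon like a malonate carbon. The benzoate is therefore the dehydrogenation product of methyl 3-prenyl-2,4-dioxocyclohexane-1-carboxylate.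
4. That dione is cut at C5–C6 (Michael) and C7–C8 (Dieckmann-type acylation) to dimethyl malonate and 7-methylocta-1,6-dien-3-one; the enone comes from 6-methylhept-5-en-2-one by kinetic Mannich reaction and elimination.
5. Ring order: ring A as a carbocycle (step 3), made aromatic (steps 4 and 5), then ring B (step 6).

Key step: step 3

Remark on the chemistry: the target has no stereocentre. Compounds 7, 8 and 9 are handled as racemic, freely tautomerising mixtures, and 7 is drawn as its dienol.

**Route**

Step 1
Reactants: 1 6-methylhept-5-en-2-one
Product: 2 1-(dimethylamino)-7-methyloct-6-en-3-one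
Conditions: LiN(iPr)2, THF, −78 °C; then CH2=NMe2+ I−, −78 °C to rt
Reagents that add atoms: dimethylmethyleneiminium iodide, C=[N+](C)C.[I-]
Why: Kinetic deprotonation by the hindered amide base at −78 °C should give the less substituted (methyl-side) lithium enolate, which is aminomethylated by the preformed iminium salt before it can equilibrate (regiospecific Mannich reaction).

Step 2
Reactants: 2 1-(dimethylamino)-7-methyloct-6-en-3-one
Product: 4 7-methylocta-1,6-dien-3-one, via methiodide 3 (not isolated)
Conditions: MeI, Et2O, rt; then aq. NaHCO3, CH2Cl2, rt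
Reagents that add atoms: none
Why: N-Methylation turns the amine into a leaving group and mild base then induces E1cB (Hofmann-type) β-elimination of trimethylamine to the vinyl ketone, which is kept cold with a trace of BHT and used at once.

Step 3
Reactants: 4 7-methylocta-1,6-dien-3-one; 5 dimethyl malonate
Product: 7 methyl 3-(3-methylbut-2-enyl)-2,4-dioxocyclohexane-1-carboxylate, via Michael adduct 6 (not isolated)
Conditions: NaOMe (1.2 equiv), MeOH, 0 °C (slow addition of 4), then reflux; cold 1 M HCl
Reagents that add atoms: none
Why: Methoxide generates the malonate anion, which adds 1,4 to the unsubstituted vinyl terminus of 4 (Michael addition, the future C5–C6 bond) to give 6; reversible enolisation of the ketone toward the prenyl-bearing methylene then lets that carbon attack one ester carbonyl and expel methoxide (Dieckmann/Claisen-type acylation, the future C7–C8 bond), closing ring A by 6-exo-trig closure. The closest known reaction type is the classical dihydroresorcinol synthesis from a malonate and an enone, which gives 4-alkoxycarbonylcyclohexane-1,3-diones. No stereocentre needs control, because the carbons bearing the ester and the prenyl group are enolisable and become sp2 in the arene. The selectivity needed is the regiochemistry of the acylation, and ring size fixes it: the α′-carbon reaches an ester through a six-membered transition state, whereas the other α-carbon could only close a four-membered ring; 1,4- over 1,2-addition is secured by the soft malonate anion and the unhindered β-carbon. The closure is pulled through by deprotonation of the product to a doubly stabilised enolate, which is why a full equivalent of base is used, and acidification should liberate 7.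

Step 4
Reactants: 7 methyl 3-(3-methylbut-2-enyl)-2,4-dioxocyclohexane-1-carboxylate
Product: 8 methyl 3-(3-methylbut-2-enyl)-2,4-dioxo-1-(phenylselanyl)cyclohexane-1-carboxylate
Conditions: LiN(iPr)2 (2.1 equiv), THF, −78 to 0 °C; PhSeBr (1.05 equiv), −78 °C; AcOH
Reagents that add atoms: phenylselanyl bromide, Br[Se]c1ccccc1
Why: In the dianion the carbon between the two ketones is tied up in the first-formed, delocalised dione enolate, so the last-formed, more basic carbanion next to the ester should take the selenium electrophile (α-selenenylation of a β-dicarbonyl dianion); enolate capture at −78 °C is far faster than addition of PhSeBr to the trisubstituted alkene, and capture at the other ring CH2 would lead to the same arene.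

Step 5
Reactants: 8 methyl 3-(3-methylbut-2-enyl)-2,4-dioxo-1-(phenylselanyl)cyclohexane-1-carboxylate
Product: 10 methyl 2,4-dihydroxy-3-(3-methylbut-2-enyl)benzoate, via selenoxide 9 (not isolated)
Conditions: 30% aq. H2O2 (2 equiv), pyridine, CH2Cl2, 0 °C to rt
Reagents that add atoms: none
Why: Oxidation to the selenoxide is followed by syn β-elimination toward the only available β-hydrogens (the ring CH2), and the cyclohexadienone so formed is a tautomer of the arene and should enolise at once (selenoxide elimination with aromatisation); pyridine buffers the selenium acids so that the prenyl alkene is left alone.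

Step 6
Reactants: 10 methyl 2,4-dihydroxy-3-(3-methylbut-2-enyl)benzoate; 11 3-methylbut-2-enal
Product: 13 methyl 7-hydroxy-2,2-dimethyl-8-(3-methylbut-2-enyl)-2H-chromene-6-carboxylate, via ortho-quinone methide 12 (not isolated)
Conditions: ethylenediammonium diacetate (0.2 equiv), xylene, 140 °C
Reagents that add atoms: none
Why: Amine-salt-catalysed condensation of the aldehyde (as its iminium ion) at the only free ring carbon ortho to a hydroxyl gives the ortho-quinone methide, which should close by oxa-6π electrocyclisation onto the unchelated oxygen (formal [3+3] chromene annulation); the prenyl-blocked carbon between the oxygens excludes the angular isomer.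

Step 7
Reactants: 13 methyl 7-hydroxy-2,2-dimethyl-8-(3-methylbut-2-enyl)-2H-chromene-6-carboxylate
Product: 14 7-hydroxy-N-methoxy-N,2,2-trimethyl-8-(3-methylbut-2-enyl)-2H-chromene-6-carboxamide
Conditions: MeNH(OMe)·HCl (3 equiv), iPrMgCl (7 equiv), THF, −20 to 0 °C
Reagents that add atoms: N,O-dimethylhydroxylamine hydrochloride, CNOC.Cl
Why: The chloromagnesium amide of N,O-dimethylhydroxylamine displaces methoxide from the ester (direct ester-to-Weinreb-amide aminolysis), the extra equivalent of iPrMgCl only converting the chelated phenol into its magnesium phenoxide.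

Step 8
Reactants: 15 2-(4-hydroxyphenyl)ethanol
Product: 16 4-(2-bromoethyl)phenol
Conditions: 48% aq. HBr, 90 °C
Reagents that add atoms: hydrogen bromide, Br
Why: The protonated primary hydroxyl is displaced by bromide (SN2), while the phenolic C–O bond is inert to HBr.

Step 9
Reactants: 16 4-(2-bromoethyl)phenol
Product: 17 [4-(2-bromoethyl)phenoxy](tert-butyl)dimethylsilane
Conditions: TBSCl, imidazole, DMF, 0 °C to rt
Reagents that add atoms: tert-butyldimethylsilyl chloride, CC(C)(C)[Si](C)(C)Cl
Why: Imidazole-mediated O-silylation of the phenol is faster than any alkylation by the primary bromide and removes the acidic proton before the Grignard step.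

Step 10
Reactants: 14 7-hydroxy-N-methoxy-N,2,2-trimethyl-8-(3-methylbut-2-enyl)-2H-chromene-6-carboxamide; 17 [4-(2-bromoethyl)phenoxy](tert-butyl)dimethylsilane
Product: 19 3-[4-(tert-butyldimethylsilyloxy)phenyl]-1-[7-hydroxy-2,2-dimethyl-8-(3-methylbut-2-enyl)-2H-chromen-6-yl]propan-1-one, via Grignard reagent 18 (not isolated)
Conditions: 17, Mg, THF, 40 °C; then 14 (3 equiv of 18 per 14), THF, 0 °C to rt; aq. NH4Cl
Reagents that add atoms: none
Why: Magnesium insertion gives the primary Grignard reagent, one equivalent of which deprotonates the phenol while a second adds to the N-methoxy-N-methylamide to give a chelated tetrahedral intermediate that releases the ketone only on work-up, so over-addition should not occur (Weinreb ketone synthesis).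

Step 11
Reactants: 19 3-[4-(tert-butyldimethylsilyloxy)phenyl]-1-[7-hydroxy-2,2-dimethyl-8-(3-methylbut-2-enyl)-2H-chromen-6-yl]propan-1-one
Product: 20 3-(4-hydroxyphenyl)-1-[7-hydroxy-2,2-dimethyl-8-(3-methylbut-2-enyl)-2H-chromen-6-yl]propan-1-one (CNP0163015.0)
Conditions: Bu4NF, AcOH, THF, 0 °C
Reagents that add atoms: none
Why: Fluoride cleaves the aryl silyl ether, driven by Si–F bond formation, and the acetic acid buffer keeps the medium near neutral so that the ketone, the chromene and the prenyl alkene should be untouched (fluoride desilylation).

**Compound list**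
1 | 6-methylhept-5-en-2-one | CC(=O)CCC=C(C)C | starting material
2 | 1-(dimethylamino)-7-methyloct-6-en-3-one | CN(C)CCC(=O)CCC=C(C)C | intermediate
3 | trimethyl(7-methyl-3-oxooct-6-enyl)ammonium iodide | C[N+](C)(C)CCC(=O)CCC=C(C)C.[I-] | intermediate
4 | 7-methylocta-1,6-dien-3-one | C=CC(=O)CCC=C(C)C | intermediate
5 | dimethyl malonate | COC(=O)CC(=O)OC | starting material
6 | dimethyl 2-(7-methyl-3-oxooct-6-enyl)propanedioate | COC(=O)C(CCC(=O)CCC=C(C)C)C(=O)OC | intermediate
7 | methyl 3-(3-methylbut-2-enyl)-2,4-dioxocyclohexane-1-carboxylate (drawn as dienol tautomer; keto forms racemic) | COC(=O)C1=C(O)C(CC=C(C)C)=C(O)CC1 | intermediate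
8 | methyl 3-(3-methylbut-2-enyl)-2,4-dioxo-1-(phenylselanyl)cyclohexane-1-carboxylate (racemic, drawn as an enol) | COC(=O)C1(CCC(O)=C(CC=C(C)C)C1=O)[Se]c1ccccc1 | intermediate
9 | methyl 3-(3-methylbut-2-enyl)-2,4-dioxo-1-(phenylseleninyl)cyclohexane-1-carboxylate (diastereomer mixture, drawn as an enol) | COC(=O)C1(CCC(O)=C(CC=C(C)C)C1=O)[Se](=O)c1ccccc1 | intermediate
10 | methyl 2,4-dihydroxy-3-(3-methylbut-2-enyl)benzoate | COC(=O)c1ccc(O)c(CC=C(C)C)c1O | intermediate
11 | 3-methylbut-2-enal | CC(C)=CC=O | starting material
12 | methyl (5Z)-2-hydroxy-5-(3-methylbut-2-enylidene)-3-(3-methylbut-2-enyl)-4-oxocyclohexa-1,6-diene-1-carboxylate (ortho-quinone methide) | COC(=O)C1=C/C(=C/C=C(C)C)C(=O)C(CC=C(C)C)=C1O | intermediate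
13 | methyl 7-hydroxy-2,2-dimethyl-8-(3-methylbut-2-enyl)-2H-chromene-6-carboxylate | COC(=O)c1cc2C=CC(C)(C)Oc2c(CC=C(C)C)c1O | intermediate
14 | 7-hydroxy-N-methoxy-N,2,2-trimethyl-8-(3-methylbut-2-enyl)-2H-chromene-6-carboxamide | CON(C)C(=O)c1cc2C=CC(C)(C)Oc2c(CC=C(C)C)c1O | intermediate
15 | 2-(4-hydroxyphenyl)ethanol | OCCc1ccc(O)cc1 | starting material
16 | 4-(2-bromoethyl)phenol | Oc1ccc(CCBr)cc1 | intermediate
17 | [4-(2-bromoethyl)phenoxy](tert-butyl)dimethylsilane | CC(C)(C)[Si](C)(C)Oc1ccc(CCBr)cc1 | intermediate
18 | 2-[4-(tert-butyldimethylsilyloxy)phenyl]ethylmagnesium bromide | CC(C)(C)[Si](C)(C)Oc1ccc(CC[Mg]Br)cc1 | intermediate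
19 | 3-[4-(tert-butyldimethylsilyloxy)phenyl]-1-[7-hydroxy-2,2-dimethyl-8-(3-methylbut-2-enyl)-2H-chromen-6-yl]propan-1-one | CC(C)=CCc1c(O)c(C(=O)CCc2ccc(O[Si](C)(C)C(C)(C)C)cc2)cc2c1OC(C)(C)C=C2 | intermediate
20 | 3-(4-hydroxyphenyl)-1-[7-hydroxy-2,2-dimethyl-8-(3-methylbut-2-enyl)-2H-chromen-6-yl]propan-1-one | CC(C)=CCc1c(O)c(C(=O)CCc2ccc(O)cc2)cc2c1OC(C)(C)C=C2 | target

**Step count**
Total steps: 11. Longest linear sequence: 9 (steps 1, 2, 3, 4, 5, 6, 7, 10, 11); steps 8 and 9 form the side branch.

**Steps most likely to fail**

1. Step 4 (and its consequence in step 5). Selenenylation may lose regiocontrol and occur at the carbon between the two ketones, where no useful elimination is possible. The selenium electrophile or, later, the peroxide/seleninic acid mixture may also attack the prenyl double bond. The fallback aromatises by hydride abstraction instead of syn-elimination. It sets out from 7: silylation (Me3SiOTf, Et3N, CH2Cl2, 0 °C) should give methyl 3-(3-methylbut-2-enyl)-2,4-bis(trimethylsilyloxy)cyclohexa-1,3-diene-1-carboxylate F1. DDQ (1.0 equiv, benzene, 0 °C to rt) should then remove hydride from the ring CH2 next to the ester-bearing carbon, giving a doubly oxygen-stabilised cation that loses a proton to form methyl 3-(3-methylbut-2-enyl)-2,4-bis(trimethylsilyloxy)benzoate F2. Brief methanolysis (K2CO3, MeOH, 0 °C) cleaves both silyl ethers, and the route is rejoined at 10.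

2. Step 3. The vinyl ketone may polymerise or take up two malonate units before ring closure, or the sequence may stall at the open-chain adduct. The fallback never handles the free enone and splits the tandem into two operations. It sets out from 2: the methiodide 3 is filtered off after the MeI treatment of step 2 and added in portions to the sodium salt of 5 (NaOMe, 2 equiv, MeOH, 0 °C). Compound 4 is then released slowly by elimination and trapped at once as 6. Compound 6 is isolated and cyclised separately under aprotic, irreversible conditions (KOtBu, THF, 0 °C to rt; then cold HCl), returning to the route at 7. No compound outside the compound list arises on this path (none, F0).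

3. Step 6. The ester-deactivated ring may condense too slowly at the one free ortho carbon, so that the aldehyde self-condenses or the mixture degrades at 140 °C. The fallback builds ring B by a sigmatropic route. It sets out from 10: the unchelated hydroxyl is alkylated with 3-chloro-3-methylbut-1-yne (K2CO3, KI, acetone, reflux) to give methyl 2-hydroxy-4-(2-methylbut-3-yn-2-yloxy)-3-(3-methylbut-2-enyl)benzoate F3. Heating in N,N-diethylaniline at about 180 °C should bring about aryl propargyl ether Claisen rearrangement to the free ortho carbon, 1,5-hydrogen shift and oxa-6π closure, rejoining the route at 13.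

**Further compounds**
F1 | step 4 | methyl 3-(3-methylbut-2-enyl)-2,4-bis(trimethylsilyloxy)cyclohexa-1,3-diene-1-carboxylate | COC(=O)C1=C(O[Si](C)(C)C)C(CC=C(C)C)=C(O[Si](C)(C)C)CC1
F2 | step 4 | methyl 3-(3-methylbut-2-enyl)-2,4-bis(trimethylsilyloxy)benzoate | COC(=O)c1ccc(O[Si](C)(C)C)c(CC=C(C)C)c1O[Si](C)(C)C
F0 | step 3 | none | none
F3 | step 6 | methyl 2-hydroxy-4-(2-methylbut-3-yn-2-yloxy)-3-(3-methylbut-2-enyl)benzoate | COC(=O)c1ccc(OC(C)(C)C#C)c(CC=C(C)C)c1O
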